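## Retrosynthetic overview

1. Target ⇐ one-pot reductive allylation of a cross-conjugated methylenedioxy dienone: hydride 1,4-addition, then the enolate takes allyl bromide trans to the side chain (sets C6).
2. Dienone ⇐ dearomatisation of a 4-sec-alkyl-3-(methoxymethoxy)phenol, in which the outer MOM oxygen closes the dioxolane onto the para carbon and then loses its methyl (new step; sets C7a from C8).
3. Phenol ⇐ 2-sec-alkylphenol whose benzylic stereocentre C8 is set by chiral phosphoric acid / Hantzsch ester transfer hydrogenation of an ortho-quinone methide (first stereocentre).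
4. Quinone methide precursor ⇐ 3,4,5-trimethoxybenzyl Grignard reagent + 4-benzyloxy-2-hydroxyacetophenone.
5. Ring order: the six-membered carbocycle is the arene of the acetophenone and is never built; the dioxolane ring is closed in the dearomatisation; no other ring is formed.

Locants: C8 is the side-chain methine; C6 and C7a follow 1,3-benzodioxole numbering. The target is (6R,7aR) with a (2S) side chain, allyl trans to the side chain.

The TRIP used in step 2 is defined by its sense of induction, as the antipode that gives the (S)-phenol.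

## Route

**Step 1**
Reactants: 1 1-[4-(benzyloxy)-2-hydroxyphenyl]ethan-1-one; 2 5-(chloromethyl)-1,2,3-trimethoxybenzene
Product: 4 rac-5-(benzyloxy)-2-[2-hydroxy-1-(3,4,5-trimethoxyphenyl)propan-2-yl]phenol, via benzylic Grignard reagent 3 (not isolated)
Conditions: 2 (2.6 equiv), Mg (3 equiv), 2-MeTHF, 0 °C; then 1, LaCl3·2LiCl (0.3 equiv), THF, 0 °C to rt; aq NH4Cl
Reagents that add atoms: none
Why: Grignard 1,2-addition to the aryl methyl ketone, in which the first equivalent is spent on the phenol and LaCl3·2LiCl suppresses enolisation; the racemic carbinol centre is erased in step 2.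

**Step 2**
Reactants: 4 rac-5-(benzyloxy)-2-[2-hydroxy-1-(3,4,5-trimethoxyphenyl)propan-2-yl]phenol
Product: 6 5-(benzyloxy)-2-[(2S)-1-(3,4,5-trimethoxyphenyl)propan-2-yl]phenol, via ortho-quinone methide 5 (not isolated)
Conditions: TRIP [3,3'-bis(2,4,6-triisopropylphenyl)-1,1'-binaphthyl-2,2'-diyl hydrogen phosphate] (5 mol%, the enantiomer that furnishes the (S)-phenol), Hantzsch ester (diethyl 2,6-dimethyl-1,4-dihydropyridine-3,5-dicarboxylate, 1.3 equiv), 5 Å MS, CH2Cl2, 0 °C to rt
Reagents that add atoms: none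
Why: chiral phosphoric acid-catalysed dehydration gives the ortho-quinone methide, held by hydrogen bonds to the chiral phosphate, and the Hantzsch ester delivers hydride to one face of the exocyclic carbon, setting C8 as (S) (organocatalytic asymmetric transfer hydrogenation of an in situ ortho-quinone methide).

**Step 3**
Reactants: 6 5-(benzyloxy)-2-[(2S)-1-(3,4,5-trimethoxyphenyl)propan-2-yl]phenol
Product: 7 4-(benzyloxy)-2-(methoxymethoxy)-1-[(2S)-1-(3,4,5-trimethoxyphenyl)propan-2-yl]benzene
Conditions: NaH (1.3 equiv), MOMCl (1.3 equiv), DMF, 0 °C to rt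
Reagents that add atoms: chloromethyl methyl ether, COCCl
Why: Williamson-type O-alkylation of the sodium phenoxide (MOM ether formation), which does not touch C8.

**Step 4**
Reactants: 7 4-(benzyloxy)-2-(methoxymethoxy)-1-[(2S)-1-(3,4,5-trimethoxyphenyl)propan-2-yl]benzene
Product: 8 3-(methoxymethoxy)-4-[(2S)-1-(3,4,5-trimethoxyphenyl)propan-2-yl]phenol
Conditions: H2 (1 atm), 10% Pd/C, EtOAc, rt
Reagents that add atoms: none
Why: hydrogenolysis of the benzyl aryl ether, to which the MOM acetal, the trimethoxyarene and the unactivated benzylic C8–H are inert.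

**Step 5**
Reactants: 8 3-(methoxymethoxy)-4-[(2S)-1-(3,4,5-trimethoxyphenyl)propan-2-yl]phenol
Product: 11 (7aS)-7a-[(2S)-1-(3,4,5-trimethoxyphenyl)propan-2-yl]-1,3-benzodioxol-5(7aH)-one, via aryloxy-λ3-iodane 9 (not isolated), via bicyclic methyloxonium acetate 10 (not isolated)
Conditions: PhI(OAc)2 (1.1 equiv), (CF3)2CHOH/CH2Cl2 (1:4), −40 to 0 °C
Reagents that add atoms: none
Why: Proposed new method: dealkylative dearomative acetal cyclisation, in which ligand exchange on trivalent iodine gives the aryloxy-λ3-iodane, loss of PhI makes the para carbon electrophilic, the outer MOM oxygen closes the five-membered ring there (5-exo) to a methyloxonium ion and acetate removes the methyl by SN2 to leave the methylenedioxy dienone; C7a is set because 1,3-allylic strain holds the C8–H in the ring plane next to the OMOM group, so the trimethoxybenzyl arm covers one face and the oxygen adds to the methyl-flanked face; the closest known reactions are the PhI(OAc)2 or PhI(OCOCF3)2 para-dearomatisation of 4-alkylresorcinol mono-ethers by an oxygen nucleophile tethered to the 3-oxygen (amide carbonyl, six-membered ring) and the dealkylative cyclisation of alkyl ethers onto cationic carbon as in halo-etherification.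

**Step 6**
Reactants: 11 (7aS)-7a-[(2S)-1-(3,4,5-trimethoxyphenyl)propan-2-yl]-1,3-benzodioxol-5(7aH)-one
Product: 13 (6R,7aR)-6-(prop-2-en-1-yl)-7a-[(2S)-1-(3,4,5-trimethoxyphenyl)propan-2-yl]-7,7a-dihydro-1,3-benzodioxol-5(6H)-one, via lithium enolate 12 (not isolated)
Conditions: LiBH(s-Bu)3 (L-Selectride, 1.05 equiv), THF, −78 °C; then allyl bromide (3 equiv), −78 to 0 °C
Reagents that add atoms: allyl bromide, C=CCBr
Why: conjugate hydride addition to the only β-unsubstituted, non-oxygenated enone gives a regiodefined enolate (reductive alkylation) that is allylated on the face opposite the pseudo-axial C7a side chain, because the dioxolane oxygen lies near the ring plane, giving the 6,7a-trans (6R) product, which is also the more stable epimer.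

## Compound list

1 | 1-[4-(benzyloxy)-2-hydroxyphenyl]ethan-1-one | CC(=O)c1ccc(OCc2ccccc2)cc1O | starting material
2 | 5-(chloromethyl)-1,2,3-trimethoxybenzene | COc1cc(CCl)cc(OC)c1OC | starting material
3 | (3,4,5-trimethoxybenzyl)magnesium chloride | COc1cc(C[Mg]Cl)cc(OC)c1OC | intermediate
4 | rac-5-(benzyloxy)-2-[2-hydroxy-1-(3,4,5-trimethoxyphenyl)propan-2-yl]phenol | CC(O)(Cc1cc(OC)c(OC)c(OC)c1)c1ccc(OCc2ccccc2)cc1O | intermediate
5 | 3-(benzyloxy)-6-[1-(3,4,5-trimethoxyphenyl)propan-2-ylidene]cyclohexa-2,4-dien-1-one (ortho-quinone methide, interconverting E/Z forms) | CC(Cc1cc(OC)c(OC)c(OC)c1)=C1C=CC(OCc2ccccc2)=CC1=O | intermediate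
6 | 5-(benzyloxy)-2-[(2S)-1-(3,4,5-trimethoxyphenyl)propan-2-yl]phenol | Oc1cc(OCc2ccccc2)ccc1[C@@H](C)Cc1cc(OC)c(OC)c(OC)c1 | intermediate
7 | 4-(benzyloxy)-2-(methoxymethoxy)-1-[(2S)-1-(3,4,5-trimethoxyphenyl)propan-2-yl]benzene | COCOc1cc(OCc2ccccc2)ccc1[C@@H](C)Cc1cc(OC)c(OC)c(OC)c1 | intermediate
8 | 3-(methoxymethoxy)-4-[(2S)-1-(3,4,5-trimethoxyphenyl)propan-2-yl]phenol | COCOc1cc(O)ccc1[C@@H](C)Cc1cc(OC)c(OC)c(OC)c1 | intermediate
9 | acetoxy(phenyl)-λ3-iodanyl ether of phenol 8 | CC(=O)OI(Oc1ccc([C@@H](C)Cc2cc(OC)c(OC)c(OC)c2)c(OCOC)c1)c1ccccc1 | intermediate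
10 | (7aS)-1-methyl-5-oxo-7a-[(2S)-1-(3,4,5-trimethoxyphenyl)propan-2-yl]-5,7a-dihydro-1,3-benzodioxol-1-ium acetate | O=C1C=C[C@]2([C@@H](C)Cc3cc(OC)c(OC)c(OC)c3)[O+](C)COC2=C1.CC(=O)[O-] | intermediate
11 | (7aS)-7a-[(2S)-1-(3,4,5-trimethoxyphenyl)propan-2-yl]-1,3-benzodioxol-5(7aH)-one | O=C1C=C[C@]2([C@@H](C)Cc3cc(OC)c(OC)c(OC)c3)OCOC2=C1 | intermediate
12 | lithium (7aR)-7a-[(2S)-1-(3,4,5-trimethoxyphenyl)propan-2-yl]-7,7a-dihydro-1,3-benzodioxol-5-olate | [Li+].[O-]C1=CC[C@]2([C@@H](C)Cc3cc(OC)c(OC)c(OC)c3)OCOC2=C1 | intermediate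
13 | (6R,7aR)-6-(prop-2-en-1-yl)-7a-[(2S)-1-(3,4,5-trimethoxyphenyl)propan-2-yl]-7,7a-dihydro-1,3-benzodioxol-5(6H)-one | C=CC[C@@H]1C[C@]2([C@@H](C)Cc3cc(OC)c(OC)c(OC)c3)OCOC2=CC1=O | target

## Summary and risks

Total step count: 6. Longest linear sequence: 6 steps (from 1).

**Most likely to fail, first: step 5 (the proposed new step).** The cationic intermediate can lose the C8 proton to a para-quinone methide. It can be attacked by the trimethoxyphenyl ring to give a spiro-indane, or be captured by acetate or solvent. The facial selectivity may also be modest. The fallback uses known chemistry and sets out from 6. Hydrogenolysis (H2, 10% Pd/C, EtOAc) removes the benzyl group and gives 4-[(2S)-1-(3,4,5-trimethoxyphenyl)propan-2-yl]benzene-1,3-diol F1. Para-hydroxylative dearomatisation with PhI(OAc)2 in MeCN/H2O at 0 °C gives (4S)-3,4-dihydroxy-4-[(2S)-1-(3,4,5-trimethoxyphenyl)propan-2-yl]cyclohexa-2,5-dien-1-one F2, a vinylogous α-hydroxy acid, whose C4 epimer is removed by chromatography. Methylenation with BrCH2Cl and Cs2CO3 in DMF at 60 °C bridges the enol and tertiary oxygens, and the route is rejoined at 11.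

**Second: step 2.** Aryl/methyl ortho-quinone methides are the well-behaved cases; here the exocyclic carbon carries methyl and arylmethyl, so E/Z control and the enantiomeric excess are less certain. The fallback replaces the quinone methide reduction by asymmetric hydrogenation of a trisubstituted stilbene, and sets out from 4. Selective O-alkylation of the phenol (NaH, MOMCl, DMF) gives rac-2-[4-(benzyloxy)-2-(methoxymethoxy)phenyl]-1-(3,4,5-trimethoxyphenyl)propan-2-ol F3. Dehydration with Burgess reagent in toluene at 50 °C gives 4-(benzyloxy)-2-(methoxymethoxy)-1-[(E)-1-(3,4,5-trimethoxyphenyl)prop-1-en-2-yl]benzene F4. Hydrogenation (H2, 50 bar, CH2Cl2) with [Ir(cod)(t-Bu-PHOX)][B(C6H3(CF3)2)4], using the ligand antipode that gives the (S)-product, leaves the benzyl ether intact and rejoins the route at 7.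

**Third: step 6.** The hydride must add next to a quaternary carbon, 1,2-reduction can compete, and the borane-complexed enolate may allylate slowly or twice. The fallback generates the enolate by deprotonation of an isolated ketone instead, and sets out from 11. Conjugate reduction with [(Ph3P)CuH]6 (0.3 equiv) in wet THF gives (7aR)-7a-[(2S)-1-(3,4,5-trimethoxyphenyl)propan-2-yl]-7,7a-dihydro-1,3-benzodioxol-5(6H)-one F5. Kinetic deprotonation at C6 with LiN(i-Pr)2 in THF at −78 °C and addition of allyl bromide (Stork–Danheiser-type alkylation of a vinylogous ester) gives 13 with the same trans selectivity.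

## Further compounds

F1 | step 5 | 4-[(2S)-1-(3,4,5-trimethoxyphenyl)propan-2-yl]benzene-1,3-diol | Oc1ccc([C@@H](C)Cc2cc(OC)c(OC)c(OC)c2)c(O)c1
F2 | step 5 | (4S)-3,4-dihydroxy-4-[(2S)-1-(3,4,5-trimethoxyphenyl)propan-2-yl]cyclohexa-2,5-dien-1-one | O=C1C=C[C@@](O)([C@@H](C)Cc2cc(OC)c(OC)c(OC)c2)C(O)=C1
F3 | step 2 | rac-2-[4-(benzyloxy)-2-(methoxymethoxy)phenyl]-1-(3,4,5-trimethoxyphenyl)propan-2-ol | CC(O)(Cc1cc(OC)c(OC)c(OC)c1)c1ccc(OCc2ccccc2)cc1OCOC
F4 | step 2 | 4-(benzyloxy)-2-(methoxymethoxy)-1-[(E)-1-(3,4,5-trimethoxyphenyl)prop-1-en-2-yl]benzene | COCOc1cc(OCc2ccccc2)ccc1/C(C)=C/c1cc(OC)c(OC)c(OC)c1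
F5 | step 6 | (7aR)-7a-[(2S)-1-(3,4,5-trimethoxyphenyl)propan-2-yl]-7,7a-dihydro-1,3-benzodioxol-5(6H)-one | O=C1CC[C@]2([C@@H](C)Cc3cc(OC)c(OC)c(OC)c3)OCOC2=C1
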